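A product curve cannot stay straight to the end, since it has to level off at the substrate charged, and the dispute over these flasks was how far along it begins to bend.

| setting | gamma | theta | epsilon | alpha | Friday's | Thursday's | Tuesday's | Monday's |
|---|---|---|---|---|---|---|---|---|
| substrate | 0.29 M | 0.29 M | 0.29 M | 0.14 M | 0.29 M | 0.29 M (fed, over 2.0 min) | 0.29 M (fed, over 2.0 min) | 0.29 M |
| partner | 1.1 equiv | 0.55 equiv | 2.2 equiv | 1.1 equiv | 1.10 equiv | 1.10 equiv | 1.10 equiv | 1.10 equiv |
| free catalyst | 0.2 mol% | 0.2 mol% | 0.2 mol% | 0.2 mol% | 0.2 mol% | 0.2 mol% | 0.2 mol% | 0.2 mol% |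
| temperature | 105 °C | 116 °C | 105 °C | 116 °C | 110 °C | 110 °C |  |  |
| remark | run made earlier | run made earlier | run made earlier | run made earlier | everything together at the start | all else is in the flask from the start; the feed brings no volume worth counting | the addition at 70 °C, then warmed to 110 °C; the feed brings no volume worth counting | everything together at the start at 70 °C, warmed to 110 °C at 2.0 min |
| time |  |  |  |  | 10 min | 10 min | 10 min | 10 min |

| run | time / min | product / % |
|---|---|---|
| gamma | 0.833 | 3.3 |
| gamma | 1.33 | 7.3 |
| gamma | 2.00 | 9.6 |
| gamma | 3.00 | 16.4 |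
| gamma | 4.00 | 21.5 |
| gamma | 6.00 | 28.4 |
| gamma | 10.0 | 47.0 |
| theta | 0.833 | 7.9 |
| theta | 1.50 | 12.3 |
| theta | 2.50 | 18.6 |
| theta | 3.00 | 24.5 |
| theta | 4.00 | 32.0 |
| theta | 5.00 | 36.0 |
| theta | 6.00 | 43.2 |
| epsilon | 0.833 | 4.5 |
| epsilon | 1.50 | 7.1 |
| epsilon | 2.50 | 13.4 |
| epsilon | 3.00 | 15.4 |
| epsilon | 4.00 | 19.7 |
| epsilon | 5.00 | 26.7 |
| epsilon | 6.00 | 29.9 |
| alpha | 0.500 | 3.4 |
| alpha | 1.50 | 12.6 |
| alpha | 3.00 | 22.4 |
| alpha | 4.00 | 29.7 |
| alpha | 6.00 | 41.4 |

(each reading ± 1 percentage point)

* the flask that comes out highest in amount of product, in percent of the substrate charged, or "all alike" when all lie within 1.5 percentage points (Friday's / Thursday's / Tuesday's / Monday's / all alike)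
* product at the end, in percent of the substrate charged, Friday's
* product at the end, in percent of the substrate charged, Thursday's
* product at the end, in percent of the substrate charged, Tuesday's
* product at the end, in percent of the substrate charged, Monday's

- steps under discussion: substrate + free catalyst -> catalyst intermediate A; catalyst intermediate A -> catalyst intermediate B; partner + catalyst intermediate B -> catalyst intermediate C; catalyst intermediate C -> by-product + catalyst intermediate D; catalyst intermediate D -> free catalyst + product

My colleague, who made the forecast, read the curves as lying between a rate that falls with the substrate and a steady one: “The curves are nearly straight with slight bending, so I take something in between.” The forecast gives Friday's 54%, Thursday's 50.5%, Tuesday's 45% and Monday's 46.5%, with Friday's highest.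

I held that each unit of catalyst keeps a steady pace as the substrate runs down, since in gamma the mean slope of the readings eases from 0.0537 min⁻¹ of the charge up to 4.00 min to 0.0470 min⁻¹ up to 10.0 min. I took the early slope, which is 0.0547 min⁻¹ of the charge in gamma and 0.0817 min⁻¹ in theta, and interpolated its logarithm to 110 °C, which gives 0.0656 min⁻¹, a rough figure, since theta carries 0.55 equiv of partner against gamma's 1.1 equiv and so differs in two settings. Dividing the loading by that slope gives 1.83 s, and this is the turnover time, the time one unit of catalyst needs to go once round and give one product. A straight line at that pace reaches 65.6% in Friday's, and, with the cold 2.0 min counted as nothing, 52.5% in Monday's, so I too put Friday's highest, with Thursday's a little below it.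

The simulation gives Friday's as highest, with Friday's 62.6%, Thursday's 60.6%, Tuesday's 52.3% and Monday's 52.4%.

    substrate + free catalyst → catalyst intermediate A (k = 19.0 L mol⁻¹ s⁻¹, Ea = 54.0 kJ mol⁻¹)
    catalyst intermediate A → catalyst intermediate B (k = 6.00 s⁻¹, Ea = 84.0 kJ mol⁻¹)
    partner + catalyst intermediate B → catalyst intermediate C (k = 14.0 L mol⁻¹ s⁻¹, Ea = 51.0 kJ mol⁻¹)
    catalyst intermediate C → by-product + catalyst intermediate D (k = 1.10 s⁻¹, Ea = 81.0 kJ mol⁻¹)
    catalyst intermediate D → free catalyst + product (k = 4.50 s⁻¹, Ea = 78.0 kJ mol⁻¹)
    (constants at 110 °C)

Friday's 62.6% lies nearer my line than the forecast, and it means a mean turnover time of 1.92 s. The neighbour of Friday's with 0.12 M of substrate, at the same equivalents and loading, gives 46.3%, a mean turnover time of 2.59 s, longer, and that dilute side is where my colleague's falling rate holds. At 110 °C the step from catalyst intermediate C to catalyst intermediate D takes 0.909 s on average, longer than the 0.222 s and 0.167 s of the two other one-molecule steps. Catalyst intermediate C is the resting state of Friday's, holding 39.4% of the catalyst at 10.0 min, more than any other form.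

The earlier runs and the new flask are simulated for substances that don't exist; scatter was added.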